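**Retrosynthetic overview**

- The diarylmethane bond between the bridging CH2 (carried by the methoxy ring B) and the bridge-bearing carbon of the trihydroxy ring A is cut. Ring A becomes a free acylphloroglucinol C-nucleophile and ring B an ortho-quinone methide released from a phenolic Mannich base (biomimetic, protecting-group-free last step).
- Enabling feature: in ring B the bridging CH2 sits on C1 between the two free phenolic OH groups at C2 and C6 and para to the C4 OMe, so ring B can dearomatise to a 6-methylidenecyclohexa-2,4-dienone. In ring A the bridged carbon is the only unsubstituted ring carbon and lies between two OH groups (enol carbon of a vinylogous acid).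
- The bridging carbon is carried first as a formyl group. It directs the twofold ortho-demethylation that fixes the O-methyl pattern of ring B, and is then turned into CH2NMe2 by reductive amination.
- Ring B: 2,4,6-trimethoxytoluene, Vilsmeier formylation, bis-ortho-demethylation, butanoylation of the last free ring carbon, reductive amination. Ring A: 2-methylphloroglucinol plus butanoyl chloride.
- No ring is formed in the route; both benzene rings come from commercial arenes and are only substituted.

Key step: step 6

Remark: the target has no stereocentre and no other stereogenic element, so it is achiral and no stereocontrol is needed.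

**Route**

Step 1
Reactants: 1 2-methylphloroglucinol (2-methylbenzene-1,3,5-triol); 2 butanoyl chloride
Product: 3 1-(2,4,6-trihydroxy-3-methylphenyl)butan-1-one
Conditions: AlCl3 (3.5 equiv), PhNO2, rt → 60 °C; then ice, 1 M HCl
Reagents that add atoms: butanoyl chloride (2), CCCC(=O)Cl
Why: Friedel–Crafts acylation: the two unsubstituted ring carbons of 1 are equivalent and each is activated by three OH groups, so a single aryl ketone should form, and the chelated ketone deactivates the ring against a second acylation.

Step 2
Reactants: 4 2,4,6-trimethoxytoluene (1,3,5-trimethoxy-2-methylbenzene); 5 N,N-dimethylformamide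
Product: 7 2,4,6-trimethoxy-3-methylbenzaldehyde, via iminium chloride 6 (not isolated)
Conditions: POCl3 (1.2 equiv), DMF, 0 °C → 60 °C; then H2O, 60 °C
Reagents that add atoms: N,N-dimethylformamide (5), CN(C)C=O; water, O
Why: Vilsmeier–Haack formylation: the two free ring positions of 4 are equivalent and activated by three methoxy groups, so the chloroiminium ion should attack once to give iminium salt 6, which water hydrolyses to the aldehyde.

Step 3
Reactants: 7 2,4,6-trimethoxy-3-methylbenzaldehyde
Product: 8 2,6-dihydroxy-4-methoxy-3-methylbenzaldehyde
Conditions: AlCl3 (5 equiv), CH2Cl2, 0 °C → reflux; then 1 M HCl, 0 °C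
Reagents that add atoms: none
Why: Chelation-assisted Lewis-acid cleavage of aryl methyl ethers: aluminium bound to the formyl oxygen activates only the two flanking methoxy groups toward attack of chloride on their methyl carbons, while the para-methoxy group, which cannot chelate, should remain.

Step 4
Reactants: 8 2,6-dihydroxy-4-methoxy-3-methylbenzaldehyde; 2 butanoyl chloride
Product: 9 3-butanoyl-2,6-dihydroxy-4-methoxy-5-methylbenzaldehyde
Conditions: butanoyl chloride (1.3 equiv), TiCl4 (3 equiv), ClCH2CH2Cl, 0 → 50 °C; then 1 M HCl
Reagents that add atoms: butanoyl chloride (2), CCCC(=O)Cl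
Why: TiCl4-mediated Friedel–Crafts C-acylation of a phenol: only one ring carbon is unsubstituted, it is ortho to a titanium phenoxide and to OMe and para to the second phenol, and TiCl4 at this temperature should be too mild to cleave the methyl ether or the formyl group.

Step 5
Reactants: 9 3-butanoyl-2,6-dihydroxy-4-methoxy-5-methylbenzaldehyde; 10 dimethylamine
Product: 12 1-{3-[(dimethylamino)methyl]-2,4-dihydroxy-6-methoxy-5-methylphenyl}butan-1-one, via iminium phenolate 11 (not isolated)
Conditions: Me2NH (2 M in THF, 3 equiv), AcOH (1 equiv), NaBH(OAc)3 (1.5 equiv), ClCH2CH2Cl, rt; pH 7 buffer work-up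
Reagents that add atoms: dimethylamine (10), CNC
Why: Reductive amination with NaBH(OAc)3: only the aldehyde condenses with the secondary amine, giving iminium phenolate 11, which the mild acetoxyborohydride should reduce without touching the hindered, chelated aryl ketone.

Step 6
Reactants: 12 1-{3-[(dimethylamino)methyl]-2,4-dihydroxy-6-methoxy-5-methylphenyl}butan-1-one; 3 1-(2,4,6-trihydroxy-3-methylphenyl)butan-1-one
Product: 14 1-{3-[(3-butanoyl-2,6-dihydroxy-4-methoxy-5-methylphenyl)methyl]-2,4,6-trihydroxy-5-methylphenyl}butan-1-one, via ortho-quinone methide 13 (not isolated)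
Conditions: 3 (1.5 equiv), 1,4-dioxane, 80 °C, slow N2 stream
Reagents that add atoms: none
Why: The zwitterionic Mannich base 12 (phenolate/ammonium) should expel dimethylamine in an E1cB-type elimination and dearomatise ring B to ortho-quinone methide 13; the only unsubstituted ring carbon of 3, an enol carbon between two OH groups, then adds to the exocyclic CH2 in a Michael (vinylogous Friedel–Crafts) reaction, and proton shifts rearomatise both rings. The closest known reaction type is the capture of ortho-quinone methides from phenolic Mannich bases by phenols and 1,3-dicarbonyl compounds, which is also the presumed natural origin of methylene-bridged acylphloroglucinols. No ring is closed and no stereocentre is created. The step needs cross-coupling over homo-coupling and C- over O-alkylation: 12 has no free ring carbon and cannot act as the nucleophile, 3 has no leaving group and cannot act as the electrophile, 3 offers a single nucleophilic carbon, and O-adducts should revert to 13 while the C-adduct is the thermodynamic sink. Removal of volatile Me2NH in the gas stream should drive the elimination and keep the medium from becoming basic enough to reopen the product.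

**Compound list**

1 | 2-methylphloroglucinol (2-methylbenzene-1,3,5-triol) | Cc1c(O)cc(O)cc1O | starting material
2 | butanoyl chloride | CCCC(=O)Cl | starting material
3 | 1-(2,4,6-trihydroxy-3-methylphenyl)butan-1-one | CCCC(=O)c1c(O)cc(O)c(C)c1O | intermediate
4 | 2,4,6-trimethoxytoluene (1,3,5-trimethoxy-2-methylbenzene) | Cc1c(OC)cc(OC)cc1OC | starting material
5 | N,N-dimethylformamide | CN(C)C=O | starting material
6 | N,N-dimethyl-1-(2,4,6-trimethoxy-3-methylphenyl)methaniminium chloride | Cc1c(OC)cc(OC)c(C=[N+](C)C)c1OC.[Cl-] | intermediate
7 | 2,4,6-trimethoxy-3-methylbenzaldehyde | Cc1c(OC)cc(OC)c(C=O)c1OC | intermediate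
8 | 2,6-dihydroxy-4-methoxy-3-methylbenzaldehyde | Cc1c(OC)cc(O)c(C=O)c1O | intermediate
9 | 3-butanoyl-2,6-dihydroxy-4-methoxy-5-methylbenzaldehyde | CCCC(=O)c1c(O)c(C=O)c(O)c(C)c1OC | intermediate
10 | dimethylamine | CNC | starting material
11 | 4-butanoyl-2-[(dimethyliminio)methyl]-3-hydroxy-5-methoxy-6-methylphenolate | CCCC(=O)c1c(O)c(C=[N+](C)C)c([O-])c(C)c1OC | intermediate
12 | 1-{3-[(dimethylamino)methyl]-2,4-dihydroxy-6-methoxy-5-methylphenyl}butan-1-one | CCCC(=O)c1c(O)c(CN(C)C)c(O)c(C)c1OC | intermediate
13 | 4-butanoyl-5-hydroxy-3-methoxy-2-methyl-6-methylidenecyclohexa-2,4-dien-1-one | C=C1C(=O)C(C)=C(OC)C(C(=O)CCC)=C1O | intermediate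
14 | 1-{3-[(3-butanoyl-2,6-dihydroxy-4-methoxy-5-methylphenyl)methyl]-2,4,6-trihydroxy-5-methylphenyl}butan-1-one | CCCC(=O)c1c(O)c(C)c(O)c(Cc2c(O)c(C)c(OC)c(C(=O)CCC)c2O)c1O | target

**Step count and risks**

Total step count: 6. Longest linear sequence: 5 (steps 2 to 6); step 1 is a one-step branch.

Steps most likely to fail:

1. Step 6. The ortho-quinone methide may form reversibly from the product side as well (retro-Michael in the warm, amine-containing medium), which would exchange the two halves and lead to homo-coupled material. If C–C bond formation is slow, the quinone methide may also be consumed by O-alkylation or self-addition. The fallback changes the electrophile precursor and the mechanism, from amine elimination to acid-catalysed dehydrative Friedel–Crafts benzylation. It sets out from 9: reduction with NaBH4 (THF/MeOH, −20 °C, inverse addition, AcOH quench) should give the benzylic alcohol 1-[2,4-dihydroxy-3-(hydroxymethyl)-6-methoxy-5-methylphenyl]butan-1-one F1. F1 and 3 with a Brønsted acid catalyst (diphenyl phosphate, 10 mol %, CH2Cl2/HFIP, rt) should ionise through protonated 13 and be captured by 3, and the route is rejoined at 14. Without a phenolate in the medium the retro-Michael pathway should be suppressed.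

2. Step 4. C-acylation of the formyl-deactivated ring may be sluggish, with competing O-acylation, loss of the formyl group by ipso-substitution, or cleavage of the methoxy group next to the new ketone. The fallback replaces intermolecular acylation by O-acylation and Fries rearrangement. It sets out from 8: butanoic anhydride, pyridine and DMAP should give 2-formyl-5-methoxy-4-methyl-1,3-phenylene dibutanoate F2. Fries rearrangement (BF3·OEt2, 60 °C) should move one acyl group to the only free ring carbon and give 4-butanoyl-2-formyl-3-hydroxy-5-methoxy-6-methylphenyl butanoate F3. Methanolysis of the remaining ester (K2CO3, MeOH, rt) rejoins the route at 9.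

3. Step 3. The second ortho-demethylation may stop at the mono-phenol, or forcing conditions may also remove the para-methoxy group. The fallback builds the O-methyl pattern by selective methylation instead of selective demethylation. It sets out from 1: Vilsmeier–Haack formylation (POCl3, DMF, EtOAc, rt; then H2O) should pass through N,N-dimethyl-1-(2,4,6-trihydroxy-3-methylphenyl)methaniminium chloride F4 and give 2,4,6-trihydroxy-3-methylbenzaldehyde F5. Mono-O-methylation of F5 at the most acidic hydroxyl, the one para to the formyl group that cannot hydrogen-bond to it (MeI, 1.0 equiv, Li2CO3, DMF, rt), rejoins the route at 8.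

**Further compounds**

F1 | step 6 | 1-[2,4-dihydroxy-3-(hydroxymethyl)-6-methoxy-5-methylphenyl]butan-1-one | CCCC(=O)c1c(O)c(CO)c(O)c(C)c1OC
F2 | step 4 | 2-formyl-5-methoxy-4-methyl-1,3-phenylene dibutanoate | Cc1c(OC)cc(OC(=O)CCC)c(C=O)c1OC(=O)CCC
F3 | step 4 | 4-butanoyl-2-formyl-3-hydroxy-5-methoxy-6-methylphenyl butanoate | CCCC(=O)c1c(O)c(C=O)c(OC(=O)CCC)c(C)c1OC
F4 | step 3 | N,N-dimethyl-1-(2,4,6-trihydroxy-3-methylphenyl)methaniminium chloride | Cc1c(O)cc(O)c(C=[N+](C)C)c1O.[Cl-]
F5 | step 3 | 2,4,6-trihydroxy-3-methylbenzaldehyde | Cc1c(O)cc(O)c(C=O)c1O
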